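**Plan**
- Retrosynthesis: the Z-alkenyl side chain is cut at the ring B aryl–alkenyl bond (back to an aryl bromide and 2-methylbut-3-yn-2-ol), the (2S)-flavanone is traced to the flat flavone, and ring C is then cut at C4a–C4, C4–C3 and O1–C2 in one operation.
- Enabling feature: the C4 carbonyl lies between C4a of the phloroglucinol-type ring A and the C3–C2 unit, with O1 ortho to C4a and C2 carrying ring B. An ortho-iodophenol therefore supplies ring A and O1, carbon monoxide supplies C4, and a ring B arylacetylene supplies C3 and C2.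
- Forward: the ring A iodophenol is made from phloroglucinol (2 steps) and the ring B alkyne from 3-bromo-4-hydroxybenzaldehyde (5 steps: propargyl ether, semihydrogenation, Claisen rearrangement, O-methylation, alkyne homologation). The three-component coupling then closes ring C, the only ring formed in the route.
- The chain is completed after the core: conjugate reduction, MOM removal, Sonogashira coupling at the bromide carried through the key step, and semihydrogenation.
- Stereochemistry: C2 (S) is set by ligand-controlled copper hydride delivery to C2 of the flavone; the Z alkene comes from syn addition of H2 to the alkyne.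

Key step: step 8

Assumption: by mapping the chromone ring onto the cyclic β-substituted enones that serve as the model for this catalyst, (S)-DTBM-SEGPHOS is taken to give the (2S)-flavanone; if a test reduction shows the opposite sense, the (R)-ligand is used and nothing else changes.

**Route**

Step 1
Reactants: 1 phloroglucinol (benzene-1,3,5-triol)
Product: 3 3,5-bis(methoxymethoxy)phenol, via mono-MOM ether 2 (not isolated)
Conditions: MOMCl (2.0 equiv), i-Pr2NEt (2.2 equiv), DMF, 0 °C to rt; chromatography
Reagents that add atoms: chloromethyl methyl ether, COCCl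
Why: Williamson-type O-alkylation of the three equivalent phenols with a limiting amount of MOMCl should give the bis-ether as the main component of a statistical mixture, from which the mono- and tris-ethers can be separated and recycled.

Step 2
Reactants: 3 3,5-bis(methoxymethoxy)phenol
Product: 4 2-iodo-3,5-bis(methoxymethoxy)phenol
Conditions: NIS (1.0 equiv), CH2Cl2, −20 to 0 °C, dark
Reagents that add atoms: N-iodosuccinimide, O=C1CCC(=O)N1I
Why: electrophilic aromatic iodination, in which 3 offers two kinds of activated carbon (C2/C6 beside the free hydroxyl and C4 between the two MOM ethers) and attack beside the hydroxyl is expected to prevail because the phenol hydrogen-bonds to NIS, C4 is flanked by two bulky MOM ethers and the ortho site is doubled, any 4-iodo isomer being removed by chromatography.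

Step 3
Reactants: 5 3-bromo-4-hydroxybenzaldehyde; 6 3-chloro-3-methylbut-1-yne
Product: 7 3-bromo-4-[(2-methylbut-3-yn-2-yl)oxy]benzaldehyde
Conditions: DBU (1.3 equiv), CuCl2·2H2O (1 mol%), MeCN, 0 °C
Reagents that add atoms: none
Why: copper-catalysed propargylic etherification of an acidic phenol with a tertiary propargylic chloride (copper acetylide, ionisation at the tertiary carbon, capture by the phenoxide), the standard way to aryl 1,1-dimethylpropargyl ethers of hydroxybenzaldehydes.

Step 4
Reactants: 7 3-bromo-4-[(2-methylbut-3-yn-2-yl)oxy]benzaldehyde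
Product: 8 3-bromo-4-[(2-methylbut-3-en-2-yl)oxy]benzaldehyde
Conditions: H2 (1 atm), Pd/CaCO3 poisoned with Pb(OAc)2, quinoline, EtOAc, rt
Reagents that add atoms: none
Why: Lindlar semihydrogenation of the terminal alkyne should stop at the vinyl group and leave the aryl bromide and the aldehyde untouched.

Step 5
Reactants: 8 3-bromo-4-[(2-methylbut-3-en-2-yl)oxy]benzaldehyde
Product: 10 3-bromo-4-hydroxy-5-(3-methylbut-2-en-1-yl)benzaldehyde, via ortho-dienone 9 (not isolated)
Conditions: PhNEt2, 140 °C
Reagents that add atoms: none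
Why: aromatic Claisen rearrangement, in which the [3,3] shift of the 1,1-dimethylallyl ether can end productively only at the one unsubstituted ortho carbon (C5), turns the allyl unit into a prenyl group and is followed by tautomerisation of the dienone, the basic solvent suppressing acid-catalysed chroman formation.

Step 6
Reactants: 10 3-bromo-4-hydroxy-5-(3-methylbut-2-en-1-yl)benzaldehyde
Product: 11 3-bromo-4-methoxy-5-(3-methylbut-2-en-1-yl)benzaldehyde
Conditions: MeI, K2CO3, DMF, rt
Reagents that add atoms: iodomethane, CI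
Why: Williamson O-methylation of an acidic (para-formyl, ortho-bromo) phenoxide, which should proceed at rt despite the two flanking groups.

Step 7
Reactants: 11 3-bromo-4-methoxy-5-(3-methylbut-2-en-1-yl)benzaldehyde
Product: 12 1-bromo-5-ethynyl-2-methoxy-3-(3-methylbut-2-en-1-yl)benzene
Conditions: dimethyl (1-diazo-2-oxopropyl)phosphonate, K2CO3, MeOH, 0 °C to rt
Reagents that add atoms: dimethyl (1-diazo-2-oxopropyl)phosphonate (Ohira–Bestmann reagent), COP(=O)(OC)C(=[N+]=[N-])C(C)=O
Why: Seyferth–Gilbert homologation in the Ohira–Bestmann variant converts the non-enolisable aryl aldehyde into the terminal alkyne under mild carbonate conditions that spare the aryl bromide and the prenyl alkene.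

Step 8
Reactants: 4 2-iodo-3,5-bis(methoxymethoxy)phenol; 12 1-bromo-5-ethynyl-2-methoxy-3-(3-methylbut-2-en-1-yl)benzene (1.2 equiv); 13 carbon monoxide
Product: 16 2-[3-bromo-4-methoxy-5-(3-methylbut-2-en-1-yl)phenyl]-5,7-bis(methoxymethoxy)-4H-chromen-4-one, via ortho-hydroxyaryl ynone 14 (not isolated), via diethylamino enone 15 (not isolated)
Conditions: PdCl2(PPh3)2 (5 mol%), CO (5 bar), Et2NH/DMF, 60 °C
Reagents that add atoms: none
Why: Zerovalent palladium formed in situ from PdCl2(PPh3)2 inserts into the C–I bond of 4, CO inserts to give an aroyl complex of divalent palladium, and transfer of the amine-deprotonated alkyne 12 followed by reductive elimination releases ynone 14, creating C4a–C4 and C4–C3. Diethylamine then adds to the ynone to give enaminone 15, and the neighbouring phenol oxygen attacks the amine-bearing carbon and expels the amine, forming O1–C2. The closest known reaction type is the palladium-catalysed carbonylative Sonogashira coupling–annulation of 2-iodophenols with terminal arylacetylenes under CO in a secondary amine, which gives flavones. Ring C closes in the 6-endo mode (6-endo-trig addition–elimination on 15, a net 6-endo-dig closure of 14), and no stereocenter is formed. Three selectivities are needed: C–I over C–Br insertion, secured by the weaker C–I bond at 60 °C under CO against a hindered aryl bromide with an ortho methoxy group; carbonylative over direct alkynylation (which would give a benzofuran), secured by CO pressure, the absence of copper and the doubly ortho-substituted aryl–palladium bond; and pyranone over the five-membered aurone, secured by the secondary-amine pathway through 15. The iodine next to the one free hydroxyl of 4 fixes the 5,7-oxygenation pattern, and the MOM ethers and the prenyl alkene should be inert.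

Step 9
Reactants: 16 2-[3-bromo-4-methoxy-5-(3-methylbut-2-en-1-yl)phenyl]-5,7-bis(methoxymethoxy)-4H-chromen-4-one
Product: 18 (2S)-2-[3-bromo-4-methoxy-5-(3-methylbut-2-en-1-yl)phenyl]-5,7-bis(methoxymethoxy)-2,3-dihydro-4H-chromen-4-one, via silyl enol ether 17 (not isolated)
Conditions: Cu(OAc)2·H2O (5 mol%), (S)-DTBM-SEGPHOS (5.5 mol%), (EtO)2MeSiH (3 equiv), toluene, 0 °C to rt; then aq NH4Cl, THF
Reagents that add atoms: none
Why: copper hydride-catalysed asymmetric conjugate reduction, known for 2-substituted chromones, in which the ligated copper hydride delivers hydride to C2 on the face selected by (S)-DTBM-SEGPHOS and so sets the (2S) centre, the enolate is held as silyl enol ether 17 so that the ketone is not reduced further, and mild hydrolysis gives the flavanone while the aryl bromide, the trisubstituted alkene and the MOM ethers should not react.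

Step 10
Reactants: 18 (2S)-2-[3-bromo-4-methoxy-5-(3-methylbut-2-en-1-yl)phenyl]-5,7-bis(methoxymethoxy)-2,3-dihydro-4H-chromen-4-one
Product: 20 (2S)-2-[3-bromo-4-methoxy-5-(3-methylbut-2-en-1-yl)phenyl]-5,7-dihydroxy-2,3-dihydro-4H-chromen-4-one, via 7-mono-MOM ether 19 (not isolated)
Conditions: 3 M aq HCl, MeOH/THF, 40 °C
Reagents that add atoms: none
Why: acid-catalysed acetal exchange with methanol removes first the peri 5-MOM ether and then the 7-MOM ether, a standard deprotection of prenylated flavanones that should not touch C2 and that is placed here, before the acid-labile tertiary allylic alcohol exists and with no free phenol next to the prenyl group.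

Step 11
Reactants: 20 (2S)-2-[3-bromo-4-methoxy-5-(3-methylbut-2-en-1-yl)phenyl]-5,7-dihydroxy-2,3-dihydro-4H-chromen-4-one; 21 2-methylbut-3-yn-2-ol (1.5 equiv)
Product: 22 (2S)-5,7-dihydroxy-2-[3-(3-hydroxy-3-methylbut-1-yn-1-yl)-4-methoxy-5-(3-methylbut-2-en-1-yl)phenyl]-2,3-dihydro-4H-chromen-4-one
Conditions: PdCl2(PhCN)2 (3 mol%), P(t-Bu)3·HBF4 (6 mol%), CuI (2 mol%), i-Pr2NH (3 equiv), DMF, rt, degassed
Reagents that add atoms: none
Why: Sonogashira coupling with a bulky electron-rich trialkylphosphine, which allows oxidative addition into electron-rich aryl bromides at rt, so the base-sensitive C2 centre is exposed only to a hindered amine at rt, where the 7-phenoxide also lowers the acidity at C3 and disfavours ring opening to the chalcone.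

Step 12
Reactants: 22 (2S)-5,7-dihydroxy-2-[3-(3-hydroxy-3-methylbut-1-yn-1-yl)-4-methoxy-5-(3-methylbut-2-en-1-yl)phenyl]-2,3-dihydro-4H-chromen-4-one
Product: 23 (2S)-5,7-dihydroxy-2-{3-[(1Z)-3-hydroxy-3-methylbut-1-en-1-yl]-4-methoxy-5-(3-methylbut-2-en-1-yl)phenyl}-2,3-dihydro-4H-chromen-4-one
Conditions: H2 (1 atm), Pd/CaCO3 poisoned with Pb(OAc)2, quinoline, EtOAc, rt, stopped at one equivalent of H2
Reagents that add atoms: none
Why: Lindlar semihydrogenation adds H2 syn to the disubstituted aryl alkyne to give the Z alkene, while the trisubstituted prenyl alkene, the ketone and the C2 centre should remain unchanged under neutral conditions.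

**Compound list**

1 | phloroglucinol (benzene-1,3,5-triol) | Oc1cc(O)cc(O)c1 | starting material
2 | 5-(methoxymethoxy)benzene-1,3-diol | COCOc1cc(O)cc(O)c1 | intermediate
3 | 3,5-bis(methoxymethoxy)phenol | COCOc1cc(O)cc(OCOC)c1 | intermediate
4 | 2-iodo-3,5-bis(methoxymethoxy)phenol | COCOc1cc(O)c(I)c(OCOC)c1 | intermediate
5 | 3-bromo-4-hydroxybenzaldehyde | O=Cc1ccc(O)c(Br)c1 | starting material
6 | 3-chloro-3-methylbut-1-yne | C#CC(C)(C)Cl | starting material
7 | 3-bromo-4-[(2-methylbut-3-yn-2-yl)oxy]benzaldehyde | O=Cc1ccc(OC(C)(C)C#C)c(Br)c1 | intermediate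
8 | 3-bromo-4-[(2-methylbut-3-en-2-yl)oxy]benzaldehyde | O=Cc1ccc(OC(C)(C)C=C)c(Br)c1 | intermediate
9 | 2-bromo-4-formyl-6-(3-methylbut-2-en-1-yl)cyclohexa-2,4-dien-1-one (racemic) | O=CC1=CC(CC=C(C)C)C(=O)C(Br)=C1 | intermediate
10 | 3-bromo-4-hydroxy-5-(3-methylbut-2-en-1-yl)benzaldehyde | O=Cc1cc(Br)c(O)c(CC=C(C)C)c1 | intermediate
11 | 3-bromo-4-methoxy-5-(3-methylbut-2-en-1-yl)benzaldehyde | COc1c(Br)cc(C=O)cc1CC=C(C)C | intermediate
12 | 1-bromo-5-ethynyl-2-methoxy-3-(3-methylbut-2-en-1-yl)benzene | COc1c(Br)cc(C#C)cc1CC=C(C)C | intermediate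
13 | carbon monoxide | [C-]#[O+] | starting material
14 | 3-[3-bromo-4-methoxy-5-(3-methylbut-2-en-1-yl)phenyl]-1-[2-hydroxy-4,6-bis(methoxymethoxy)phenyl]prop-2-yn-1-one | COc1c(Br)cc(C#CC(=O)c2c(O)cc(OCOC)cc2OCOC)cc1CC=C(C)C | intermediate
15 | (2E)-3-[3-bromo-4-methoxy-5-(3-methylbut-2-en-1-yl)phenyl]-3-(diethylamino)-1-[2-hydroxy-4,6-bis(methoxymethoxy)phenyl]prop-2-en-1-one | CCN(CC)/C(=C/C(=O)c1c(O)cc(OCOC)cc1OCOC)c1cc(Br)c(OC)c(CC=C(C)C)c1 | intermediate
16 | 2-[3-bromo-4-methoxy-5-(3-methylbut-2-en-1-yl)phenyl]-5,7-bis(methoxymethoxy)-4H-chromen-4-one | COc1c(Br)cc(C2=CC(=O)c3c(OCOC)cc(OCOC)cc3O2)cc1CC=C(C)C | intermediate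
17 | (2S)-2-[3-bromo-4-methoxy-5-(3-methylbut-2-en-1-yl)phenyl]-4-{[diethoxy(methyl)silyl]oxy}-5,7-bis(methoxymethoxy)-2H-chromene | COc1c(Br)cc([C@@H]2C=C(O[Si](C)(OCC)OCC)c3c(OCOC)cc(OCOC)cc3O2)cc1CC=C(C)C | intermediate
18 | (2S)-2-[3-bromo-4-methoxy-5-(3-methylbut-2-en-1-yl)phenyl]-5,7-bis(methoxymethoxy)-2,3-dihydro-4H-chromen-4-one | COc1c(Br)cc([C@@H]2CC(=O)c3c(OCOC)cc(OCOC)cc3O2)cc1CC=C(C)C | intermediate
19 | (2S)-2-[3-bromo-4-methoxy-5-(3-methylbut-2-en-1-yl)phenyl]-5-hydroxy-7-(methoxymethoxy)-2,3-dihydro-4H-chromen-4-one | COc1c(Br)cc([C@@H]2CC(=O)c3c(O)cc(OCOC)cc3O2)cc1CC=C(C)C | intermediate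
20 | (2S)-2-[3-bromo-4-methoxy-5-(3-methylbut-2-en-1-yl)phenyl]-5,7-dihydroxy-2,3-dihydro-4H-chromen-4-one | COc1c(Br)cc([C@@H]2CC(=O)c3c(O)cc(O)cc3O2)cc1CC=C(C)C | intermediate
21 | 2-methylbut-3-yn-2-ol | CC(C)(O)C#C | starting material
22 | (2S)-5,7-dihydroxy-2-[3-(3-hydroxy-3-methylbut-1-yn-1-yl)-4-methoxy-5-(3-methylbut-2-en-1-yl)phenyl]-2,3-dihydro-4H-chromen-4-one | COc1c(C#CC(C)(C)O)cc([C@@H]2CC(=O)c3c(O)cc(O)cc3O2)cc1CC=C(C)C | intermediate
23 | (2S)-5,7-dihydroxy-2-{3-[(1Z)-3-hydroxy-3-methylbut-1-en-1-yl]-4-methoxy-5-(3-methylbut-2-en-1-yl)phenyl}-2,3-dihydro-4H-chromen-4-one | COc1c(/C=C\C(C)(C)O)cc([C@@H]2CC(=O)c3c(O)cc(O)cc3O2)cc1CC=C(C)C | target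

**Step count and risks**

Total step count: 12. Longest linear sequence: 10 steps (steps 3 to 12, from 3-bromo-4-hydroxybenzaldehyde); the ring A branch (steps 1 and 2) joins at step 8.

Steps most likely to fail:

1. Step 8. The aroyl–palladium species may be bypassed by direct alkynylation (leading to a benzofuran) or captured by diethylamine as an amide; insertion into the C–Br bond may compete at the temperature needed; and ring closure may go 5-exo. Fallback: the ynone is made without carbon monoxide and cyclised separately, setting out from 3 and 12. Magnesium-mediated ortho-formylation of 3 (MgCl2, Et3N, paraformaldehyde, MeCN, reflux) should give 2-hydroxy-4,6-bis(methoxymethoxy)benzaldehyde F1, formylated only beside the free hydroxyl. The bromomagnesium acetylide of 12 (EtMgBr, THF, 0 °C to rt, no halogen–metal exchange at the bromide) is added to F1 that has first been deprotonated with one equivalent of EtMgBr, giving racemic 3-[3-bromo-4-methoxy-5-(3-methylbut-2-en-1-yl)phenyl]-1-[2-hydroxy-4,6-bis(methoxymethoxy)phenyl]prop-2-yn-1-ol F2. MnO2 in CH2Cl2 oxidises this benzylic propargylic alcohol to ynone 14, now isolated, and Et2NH in EtOH closes ring C through 15, coming back to the route at 16.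

2. Step 9. Hydride transfer to the electron-rich 5,7-dioxygenated flavone may be slow, facial discrimination may be insufficient, the ketone may be reduced further, or the enolate may open ring C by loss of the phenoxide and erode the enantiomeric purity. Fallback: reduction and enantioselection are separated, setting out from 16. Conjugate reduction with LiBH(s-Bu)3 (THF, −78 °C) gives racemic 2-[3-bromo-4-methoxy-5-(3-methylbut-2-en-1-yl)phenyl]-5,7-bis(methoxymethoxy)-2,3-dihydro-4H-chromen-4-one F3. Kinetic resolution by asymmetric transfer hydrogenation (RhCl(Cp*)(TsDPEN), the ligand enantiomer matched to the (2R)-ketone, HCO2H/Et3N, EtOAc, rt) reduces the (2R)-enantiomer to the cis alcohol (2R,4R)-2-[3-bromo-4-methoxy-5-(3-methylbut-2-en-1-yl)phenyl]-5,7-bis(methoxymethoxy)-3,4-dihydro-2H-chromen-4-ol F4. The unreacted (2S)-ketone is separated by chromatography and comes back to the route at 18, at the cost of half the material.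

3. Step 11. Oxidative addition into the hindered, electron-rich C–Br bond may be too slow at rt, the chelating phenoxide may tie up palladium or copper, and any heating in amine risks reversible ring opening to the chalcone and loss of configuration at C2. Fallback: the order of coupling and deprotection is changed, setting out from 18, so that a neutral substrate without phenols is coupled. Sonogashira coupling of 18 with 21 (PdCl2(PPh3)2, CuI, Et3N, THF, up to 50 °C) gives (2S)-2-[3-(3-hydroxy-3-methylbut-1-yn-1-yl)-4-methoxy-5-(3-methylbut-2-en-1-yl)phenyl]-5,7-bis(methoxymethoxy)-2,3-dihydro-4H-chromen-4-one F5. The conditions of step 10 then remove the MOM ethers, through (2S)-5-hydroxy-2-[3-(3-hydroxy-3-methylbut-1-yn-1-yl)-4-methoxy-5-(3-methylbut-2-en-1-yl)phenyl]-7-(methoxymethoxy)-2,3-dihydro-4H-chromen-4-one F6, and the sequence comes back to the route at 22. The tertiary propargylic alcohol is far less prone to ionise in acid than the allylic alcohol of the target.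

**Further compounds**

F1 | step 8 | 2-hydroxy-4,6-bis(methoxymethoxy)benzaldehyde | COCOc1cc(O)c(C=O)c(OCOC)c1
F2 | step 8 | 3-[3-bromo-4-methoxy-5-(3-methylbut-2-en-1-yl)phenyl]-1-[2-hydroxy-4,6-bis(methoxymethoxy)phenyl]prop-2-yn-1-ol (racemic) | COc1c(Br)cc(C#CC(O)c2c(O)cc(OCOC)cc2OCOC)cc1CC=C(C)C
F3 | step 9 | 2-[3-bromo-4-methoxy-5-(3-methylbut-2-en-1-yl)phenyl]-5,7-bis(methoxymethoxy)-2,3-dihydro-4H-chromen-4-one (racemic) | COc1c(Br)cc(C2CC(=O)c3c(OCOC)cc(OCOC)cc3O2)cc1CC=C(C)C
F4 | step 9 | (2R,4R)-2-[3-bromo-4-methoxy-5-(3-methylbut-2-en-1-yl)phenyl]-5,7-bis(methoxymethoxy)-3,4-dihydro-2H-chromen-4-ol | COc1c(Br)cc([C@H]2C[C@@H](O)c3c(OCOC)cc(OCOC)cc3O2)cc1CC=C(C)C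
F5 | step 11 | (2S)-2-[3-(3-hydroxy-3-methylbut-1-yn-1-yl)-4-methoxy-5-(3-methylbut-2-en-1-yl)phenyl]-5,7-bis(methoxymethoxy)-2,3-dihydro-4H-chromen-4-one | COc1c(C#CC(C)(C)O)cc([C@@H]2CC(=O)c3c(OCOC)cc(OCOC)cc3O2)cc1CC=C(C)C
F6 | step 11 | (2S)-5-hydroxy-2-[3-(3-hydroxy-3-methylbut-1-yn-1-yl)-4-methoxy-5-(3-methylbut-2-en-1-yl)phenyl]-7-(methoxymethoxy)-2,3-dihydro-4H-chromen-4-one | COc1c(C#CC(C)(C)O)cc([C@@H]2CC(=O)c3c(O)cc(OCOC)cc3O2)cc1CC=C(C)C
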